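Everything rests on building the quinone ring (ring B, C1'–C6') de novo on a preformed 2H-chromene (rings A and C). An ynone that carries C5', C6', the C1' carbonyl and the methoxylated C2' is annulated with diethyl benzyloxymalonate, which supplies C3' and the oxygenated C4': conjugate addition forms C4'–C5', Claisen closure forms C2'–C3', and loss of the spare ester carbon aromatises the ring. The step exploits the contiguous C1'–C4' oxygenation of ring B, each oxygen arriving on its own carbon in distinguishable form. Asymmetric hydrogenation of C3=C4 then sets C3; hydrogenolysis and air unveil the hydroxyquinone, and acidic methanol methylates O3'.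

Key step: step 5

Numbering used: quinone ring C1'(=O), C2'(OMe), C3'(OMe), C4'(=O), C5'(bears the chroman), C6'(H); chroman O1, C2, C3, C4, C4a–C8a. The target is (3S).

Remark: 2,3-dimethoxybenzene-1,4-diol (1) and diethyl 2-(benzyloxy)malonate (13) are taken as catalogue compounds; 1 is otherwise reached by dithionite reduction of commercial 2,3-dimethoxy-1,4-benzoquinone.

Remark: which antipode of the iridium ligand delivers the 3S product is to be fixed in a trial run; step 6 assumes that antipode.

Step 1
Reactants: 1 2,3-dimethoxybenzene-1,4-diol; 2 benzyl bromide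
Product: 3 4-(benzyloxy)-2,3-dimethoxyphenol
Conditions: BnBr (0.9 equiv), K2CO3, acetone, 50 °C, N2
Reagents that add atoms: benzyl bromide, BrCc1ccccc1
Why: Williamson O-alkylation of one of two equivalent phenols; with the electrophile limiting, the mono-ether should dominate and unreacted diol is recovered.

Step 2
Reactants: 3 4-(benzyloxy)-2,3-dimethoxyphenol; 4 paraformaldehyde
Product: 5 5-(benzyloxy)-2-hydroxy-3,4-dimethoxybenzaldehyde
Conditions: MgCl2, Et3N, (CH2O)n, MeCN, reflux
Reagents that add atoms: paraformaldehyde (as formaldehyde), C=O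
Why: Magnesium-phenoxide-directed ortho-formylation (Casnati–Skattebøl reaction) can only attack the single free ortho carbon, a second formaldehyde acting as hydride acceptor.

Step 3
Reactants: 5 5-(benzyloxy)-2-hydroxy-3,4-dimethoxybenzaldehyde; 6 acrolein
Product: 7 6-(benzyloxy)-7,8-dimethoxy-2H-chromene-3-carbaldehyde
Conditions: K2CO3, 1,4-dioxane, reflux
Reagents that add atoms: acrolein, C=CC=O
Why: Domino oxa-Michael addition of the phenoxide to acrolein and intramolecular aldol condensation onto the aryl aldehyde should close ring C and leave the conjugated chromene aldehyde.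

Step 4
Reactants: 7 6-(benzyloxy)-7,8-dimethoxy-2H-chromene-3-carbaldehyde; 8 (trimethylsilyl)diazomethane; 9 N,2-dimethoxy-N-methylacetamide
Product: 12 4-[6-(benzyloxy)-7,8-dimethoxy-2H-chromen-3-yl]-1-methoxybut-3-yn-2-one, via terminal alkyne 10 (not isolated), via lithium acetylide 11 (not isolated)
Conditions: TMSCHN2, n-BuLi, THF, −78 → 0 °C; then n-BuLi, −78 °C; then 9, −78 → −20 °C; aq. NH4Cl
Reagents that add atoms: (trimethylsilyl)diazomethane, C[Si](C)(C)C=[N+]=[N-]; N,2-dimethoxy-N-methylacetamide, COCC(=O)N(C)OC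
Why: Colvin rearrangement (addition of lithiated TMS-diazomethane, Peterson elimination, loss of N2 and 1,2-shift in the alkylidene carbene) should turn the enal into the enyne, whose lithium acetylide is acylated once at the chelate-stabilised Weinreb amide.

Step 5
Reactants: 12 4-[6-(benzyloxy)-7,8-dimethoxy-2H-chromen-3-yl]-1-methoxybut-3-yn-2-one; 13 diethyl 2-(benzyloxy)malonate
Product: 17 4-(benzyloxy)-5-[6-(benzyloxy)-7,8-dimethoxy-2H-chromen-3-yl]-2-methoxybenzene-1,3-diol, via Michael adduct 14 (not isolated), via cyclic keto ester 15 (not isolated), via keto acid 16 (not isolated)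
Conditions: NaOEt, EtOH, 0 °C → reflux, N2; then 2 M aq. NaOH, 50 °C; then AcOH to pH 5, rt
Reagents that add atoms: diethyl 2-(benzyloxy)malonate, CCOC(=O)C(OCc1ccccc1)C(=O)OCC
Why: The sodium enolate of 13 adds in conjugate fashion to the alkyne terminus C5' of 12 (bond C4'–C5'); adduct 14 equilibrates to its Z isomer by reversible ethoxide or malonate addition, and the enolate at the methoxy-bearing C2' then displaces ethoxide from one ester (bond C2'–C3') to give the cyclic 1,3-diketonate 15, whose remaining ester is hydrolysed and lost as CO2 from the β-keto acid 16 on acidification, so that the ring aromatises. The closest known reaction type is the Michael–Claisen condensation of conjugated alkynones with malonic esters to resorcylates, here run with a 2-alkoxymalonate so that aromatisation occurs by decarboxylation. The carbocycle is the only ring closed, by a 6-exo-trig acyl substitution of the C2' enolate on the ester carbonyl; the first bond is made intermolecularly. No stereocentre survives the step, because the quaternary C4' of 15 becomes an aromatic carbon. The step needs 1,4- rather than 1,2- or 1,6-addition and C- rather than O-acylation: the soft stabilised carbanion and the cumulene that attack at chromene C4 would create secure the first, and an enol lactone formed by O-acylation cannot aromatise and is reopened by ethoxide, whereas diketonate 15 is a thermodynamic sink. Because the four oxygens of ring B arrive on four different carbons (OH at C1', OMe at C2', OH at C3', OBn at C4'), no later regiochemical choice is left open.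

Step 6
Reactants: 17 4-(benzyloxy)-5-[6-(benzyloxy)-7,8-dimethoxy-2H-chromen-3-yl]-2-methoxybenzene-1,3-diol
Product: 18 4-(benzyloxy)-5-[(3S)-6-(benzyloxy)-7,8-dimethoxy-3,4-dihydro-2H-chromen-3-yl]-2-methoxybenzene-1,3-diol
Conditions: H2 (50 bar), [Ir(cod)(tBu-PHOX)]B[3,5-(CF3)2C6H3]4 (2 mol%; tBu-PHOX = 4-tert-butyl-2-[2-(diphenylphosphanyl)phenyl]-4,5-dihydrooxazole, antipode chosen for 3S), CH2Cl2, rt
Reagents that add atoms: none
Why: Iridium-catalysed asymmetric hydrogenation of a 3-aryl-2H-chromene: the cationic N,P-ligated catalyst should add H2 to one enantiotopic face of the trisubstituted C3=C4 bond, so C3 is set by catalyst control while benzyl ethers, phenols and arenes are left alone.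

Step 7
Reactants: 18 4-(benzyloxy)-5-[(3S)-6-(benzyloxy)-7,8-dimethoxy-3,4-dihydro-2H-chromen-3-yl]-2-methoxybenzene-1,3-diol
Product: 20 3-hydroxy-5-[(3S)-6-hydroxy-7,8-dimethoxy-3,4-dihydro-2H-chromen-3-yl]-2-methoxycyclohexa-2,5-diene-1,4-dione, via benzenetriol 19 (not isolated)
Conditions: H2 (1 atm), Pd/C, EtOAc–MeOH, rt; then N2 purge, then air, rt
Reagents that add atoms: none
Why: Heterogeneous hydrogenolysis should cleave both aryl benzyl ethers, and the resulting hydroxyhydroquinone, the most electron-rich ring, is dehydrogenated by air over the same palladium to the 2-hydroxy-1,4-benzoquinone, whereas the ring A chromanol is not oxidised by oxygen and C3 is untouched.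

Step 8
Reactants: 20 3-hydroxy-5-[(3S)-6-hydroxy-7,8-dimethoxy-3,4-dihydro-2H-chromen-3-yl]-2-methoxycyclohexa-2,5-diene-1,4-dione; 21 methanol
Product: 22 5-[(3S)-6-hydroxy-7,8-dimethoxy-3,4-dihydro-2H-chromen-3-yl]-2,3-dimethoxycyclohexa-2,5-diene-1,4-dione
Conditions: TsOH·H2O (0.2 equiv), MeOH, 45 °C
Reagents that add atoms: methanol, CO
Why: Acid-catalysed addition–elimination of methanol at the vinylogous carboxylic acid (Fischer-type esterification of a hydroxyquinone) is reversible and should settle on the para-quinone dimethyl ether, while the phenol, the aryl ethers and the base-sensitive C3–H are left alone.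

Compound list
1 | 2,3-dimethoxybenzene-1,4-diol | COc1c(O)ccc(O)c1OC | starting material
2 | benzyl bromide | BrCc1ccccc1 | starting material
3 | 4-(benzyloxy)-2,3-dimethoxyphenol | COc1c(O)ccc(OCc2ccccc2)c1OC | intermediate
4 | paraformaldehyde (as formaldehyde) | C=O | starting material
5 | 5-(benzyloxy)-2-hydroxy-3,4-dimethoxybenzaldehyde | O=Cc1cc(OCc2ccccc2)c(OC)c(OC)c1O | intermediate
6 | acrolein (prop-2-enal) | C=CC=O | starting material
7 | 6-(benzyloxy)-7,8-dimethoxy-2H-chromene-3-carbaldehyde | O=CC1=Cc2cc(OCc3ccccc3)c(OC)c(OC)c2OC1 | intermediate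
8 | (trimethylsilyl)diazomethane | C[Si](C)(C)C=[N+]=[N-] | starting material
9 | N,2-dimethoxy-N-methylacetamide | COCC(=O)N(C)OC | starting material
10 | 6-(benzyloxy)-3-ethynyl-7,8-dimethoxy-2H-chromene | C#CC1=Cc2cc(OCc3ccccc3)c(OC)c(OC)c2OC1 | intermediate (not isolated)
11 | lithium acetylide of 10 | [Li]C#CC1=Cc2cc(OCc3ccccc3)c(OC)c(OC)c2OC1 | intermediate (not isolated)
12 | 4-[6-(benzyloxy)-7,8-dimethoxy-2H-chromen-3-yl]-1-methoxybut-3-yn-2-one | COCC(=O)C#CC1=Cc2cc(OCc3ccccc3)c(OC)c(OC)c2OC1 | intermediate
13 | diethyl 2-(benzyloxy)malonate | CCOC(=O)C(OCc1ccccc1)C(=O)OCC | starting material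
14 | diethyl 2-(benzyloxy)-2-{(1Z)-1-[6-(benzyloxy)-7,8-dimethoxy-2H-chromen-3-yl]-4-methoxy-3-oxobut-1-en-1-yl}propanedioate | COCC(=O)/C=C(\C(OCc1ccccc1)(C(=O)OCC)C(=O)OCC)C1=Cc2cc(OCc3ccccc3)c(OC)c(OC)c2OC1 | intermediate (not isolated)
15 | ethyl 1-(benzyloxy)-6-[6-(benzyloxy)-7,8-dimethoxy-2H-chromen-3-yl]-3-methoxy-2,4-dioxocyclohex-5-ene-1-carboxylate (racemic, enolised) | CCOC(=O)C1(OCc2ccccc2)C(=O)C(OC)C(=O)C=C1C1=Cc2cc(OCc3ccccc3)c(OC)c(OC)c2OC1 | intermediate (not isolated)
16 | 1-(benzyloxy)-6-[6-(benzyloxy)-7,8-dimethoxy-2H-chromen-3-yl]-3-methoxy-2,4-dioxocyclohex-5-ene-1-carboxylic acid (racemic, enolised) | OC(=O)C1(OCc2ccccc2)C(=O)C(OC)C(=O)C=C1C1=Cc2cc(OCc3ccccc3)c(OC)c(OC)c2OC1 | intermediate (not isolated)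
17 | 4-(benzyloxy)-5-[6-(benzyloxy)-7,8-dimethoxy-2H-chromen-3-yl]-2-methoxybenzene-1,3-diol | COc1c(O)c(OCc2ccccc2)c(cc1O)C1=Cc2cc(OCc3ccccc3)c(OC)c(OC)c2OC1 | intermediate
18 | 4-(benzyloxy)-5-[(3S)-6-(benzyloxy)-7,8-dimethoxy-3,4-dihydro-2H-chromen-3-yl]-2-methoxybenzene-1,3-diol | COc1c(O)c(OCc2ccccc2)c(cc1O)[C@H]1COc2c(cc(OCc3ccccc3)c(OC)c2OC)C1 | intermediate
19 | 6-[(3S)-6-hydroxy-7,8-dimethoxy-3,4-dihydro-2H-chromen-3-yl]-3-methoxybenzene-1,2,4-triol | COc1c(O)c(O)c(cc1O)[C@H]1COc2c(cc(O)c(OC)c2OC)C1 | intermediate (not isolated)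
20 | 3-hydroxy-5-[(3S)-6-hydroxy-7,8-dimethoxy-3,4-dihydro-2H-chromen-3-yl]-2-methoxycyclohexa-2,5-diene-1,4-dione | COC1=C(O)C(=O)C([C@H]2COc3c(cc(O)c(OC)c3OC)C2)=CC1=O | intermediate
21 | methanol | CO | starting material
22 | 5-[(3S)-6-hydroxy-7,8-dimethoxy-3,4-dihydro-2H-chromen-3-yl]-2,3-dimethoxycyclohexa-2,5-diene-1,4-dione | COC1=C(OC)C(=O)C([C@H]2COc3c(cc(O)c(OC)c3OC)C2)=CC1=O | target

Total step count: 8
Longest linear sequence: 8 steps (1 → 22)

Steps most likely to fail

Step 5. The tertiary alkoxymalonate anion may add too slowly to the hindered alkyne terminus, so that ethoxide addition and oligomerisation of the enynone prevail, or the adduct may not reach the Z geometry that closure needs. The fallback sets out from 12 and returns at 17. The ynone is hydrated through its pyrrolidine enaminone (pyrrolidine, EtOH; then aq. AcOH) to 1-[6-(benzyloxy)-7,8-dimethoxy-2H-chromen-3-yl]-4-methoxybutane-1,3-dione F1. Its dianion (LDA, THF, −78 → 0 °C) is acylated at the methoxy-bearing terminus with 2-(benzyloxy)-N-methoxy-N-methylacetamide to give 6-(benzyloxy)-1-[6-(benzyloxy)-7,8-dimethoxy-2H-chromen-3-yl]-4-methoxyhexane-1,3,5-trione F2. Aqueous KOH in MeOH should then bring about the polyketide-type aldol cyclodehydration of the benzyloxymethyl terminus onto the chromenyl ketone, which leads back to 17. The same two ring bonds are made, but in two operations and with C4'–C5' formed by aldol addition instead of conjugate addition.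

Step 6. Turnover may be low or facial discrimination poor, because the ortho-benzyloxy group twists and shields the styrenic C3=C4 bond and the free phenols can bind iridium. The fallback sets out from 17 and returns at 22. Hydrogenation over Pd/C (H2, EtOAc–MeOH) reduces the C3=C4 bond without stereocontrol and cleaves both benzyl ethers to racemic 6-(6-hydroxy-7,8-dimethoxy-3,4-dihydro-2H-chromen-3-yl)-3-methoxybenzene-1,2,4-triol F3. Air converts this into racemic 3-hydroxy-5-(6-hydroxy-7,8-dimethoxy-3,4-dihydro-2H-chromen-3-yl)-2-methoxycyclohexa-2,5-diene-1,4-dione F4. Methylation as in step 8 gives racemic 5-(6-hydroxy-7,8-dimethoxy-3,4-dihydro-2H-chromen-3-yl)-2,3-dimethoxycyclohexa-2,5-diene-1,4-dione F5. Preparative chromatography on a chiral stationary phase (supercritical CO2/MeOH on an amylose carbamate phase) then separates 22 from 5-[(3R)-6-hydroxy-7,8-dimethoxy-3,4-dihydro-2H-chromen-3-yl]-2,3-dimethoxycyclohexa-2,5-diene-1,4-dione F6.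

Step 8. The vinylogous esterification may stay incomplete or lose selectivity through acid-promoted conjugate addition of methanol or of the ring A phenol to the quinone, or through tautomerisation at C3. The fallback sets out from 20 and returns at 22. Irreversible O-alkylation replaces the equilibrium process: (trimethylsilyl)diazomethane in toluene–MeOH at 0 °C should methylate only the strongly acidic hydroxyquinone hydroxyl, the far less acidic ring A phenol being left, and give 22 directly. No new compound is made on this way.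

Further compounds
F1 | step 5 | 1-[6-(benzyloxy)-7,8-dimethoxy-2H-chromen-3-yl]-4-methoxybutane-1,3-dione | COCC(=O)CC(=O)C1=Cc2cc(OCc3ccccc3)c(OC)c(OC)c2OC1
F2 | step 5 | 6-(benzyloxy)-1-[6-(benzyloxy)-7,8-dimethoxy-2H-chromen-3-yl]-4-methoxyhexane-1,3,5-trione (racemic, enolised) | O=C(COCc1ccccc1)C(OC)C(=O)CC(=O)C1=Cc2cc(OCc3ccccc3)c(OC)c(OC)c2OC1
F3 | step 6 | racemic 6-(6-hydroxy-7,8-dimethoxy-3,4-dihydro-2H-chromen-3-yl)-3-methoxybenzene-1,2,4-triol | COc1c(O)c(O)c(cc1O)C1COc2c(cc(O)c(OC)c2OC)C1
F4 | step 6 | racemic 3-hydroxy-5-(6-hydroxy-7,8-dimethoxy-3,4-dihydro-2H-chromen-3-yl)-2-methoxycyclohexa-2,5-diene-1,4-dione | COC1=C(O)C(=O)C(C2COc3c(cc(O)c(OC)c3OC)C2)=CC1=O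
F5 | step 6 | racemic 5-(6-hydroxy-7,8-dimethoxy-3,4-dihydro-2H-chromen-3-yl)-2,3-dimethoxycyclohexa-2,5-diene-1,4-dione | COC1=C(OC)C(=O)C(C2COc3c(cc(O)c(OC)c3OC)C2)=CC1=O
F6 | step 6 | 5-[(3R)-6-hydroxy-7,8-dimethoxy-3,4-dihydro-2H-chromen-3-yl]-2,3-dimethoxycyclohexa-2,5-diene-1,4-dione | COC1=C(OC)C(=O)C([C@@H]2COc3c(cc(O)c(OC)c3OC)C2)=CC1=O
F0 | step 8 | none | none
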